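Left-handed product is what these flasks are run for, and this note says what to expect of it.

common to all: left-handed substrate 23 mM; racemization catalyst 23 µM; right-handed substrate 23 mM

| flask | reagent | time | remark |
|---|---|---|---|
| beta | 50.6 mM (fed, over 2.40 h) | 3.0 h | a stirred flask in which reagent is dosed at a steady rate over 2.40 h without added volume, worked up at 3.0 h |
| gamma | 50.6 mM |  | one stirred flow tank at steady state, fed with the mixture as stated, mean residence time 3.0 h |
| theta | 50.6 mM | 3.0 h | everything together in a closed stirred flask, run for 3.0 h |
| alpha | 50.6 mM |  | one stirred flow tank at steady state, fed with the mixture as stated, mean residence time 15.0 h |

* the set-up with the highest amount of left-handed product at the outlet or at the end, in percent of the left-handed substrate and right-handed substrate together put in ("none" if the first two lie within 2 percentage points) (beta / gamma / theta / alpha / none)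
* amount of left-handed product at the outlet or at the end, in percent of the left-handed substrate and right-handed substrate together put in, beta
* amount of left-handed product at the outlet or at the end, in percent of the left-handed substrate and right-handed substrate together put in, gamma
* amount of left-handed product at the outlet or at the end, in percent of the left-handed substrate and right-handed substrate together put in, theta
* amount of left-handed product at the outlet or at the end, in percent of the left-handed substrate and right-handed substrate together put in, alpha

- reagent is single-handed; left-handed substrate and right-handed substrate are mirror images of each other, charged as a racemate, each of them at the stated concentration
- for a step with 2 of a species take k times the square, and two of it per event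
- the stated concentrations are those of everything mixed, before any reaction; amounts are the same in each set-up
- the feed brings no volume worth counting
- run time (beta): 3.0 h
- the handed part of reagent does not stay in what it makes, so the products of the two hands are mirror images too

    reagent + left-handed substrate → left-handed product (k1 = 0.0013 L mol⁻¹ s⁻¹)
    reagent + right-handed substrate → right-handed product (k2 = 5.7 × 10⁻⁴ L mol⁻¹ s⁻¹)
    left-handed substrate + racemization catalyst ⇌ right-handed substrate + racemization catalyst, rate k3*[racemization catalyst]*[left-handed substrate] forward; the back reaction follows from the equilibrium constant (k3 = 51 L mol⁻¹ s⁻¹)
    2 racemization catalyst → spent catalyst (k4 = 16 L mol⁻¹ s⁻¹)

1. In each flask: both substrates in equal parts, reagent and racemization catalyst. Reagent stands at 1.10 of the two substrates together, so they are the limiting reagent.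

2. At equal concentration, left-handed substrate takes up reagent 2.28 times as fast as right-handed substrate.

3. The catalyst swaps the hands with a half-life of 0.164 h at full charge, forward step alone. Left-handed substrate has a half-life of 2.93 h by its reaction with reagent, with reagent held at its charge.

4. The catalyst destroys itself. By that loss alone, in theta, 0.112 of its charge stands after 3.0 h, and the swap half-life is then 1.47 h, still shorter than the reaction's.

5. So the substrates should stay nearly equal, and 0.695 of each unit of reagent spent should end in left-handed product: the left-handed share.

6. Do not top up the catalyst: at charge the swap is already the faster process.

7. This reckoning stops at the share; how much reagent is spent remains open. The forecast puts the share lower, at 68 to 69%, and gives 15.9 % for beta, 18.9 % for gamma, 23.3 % for theta and 37.5 % for alpha, with alpha best: “the yield is set mainly by overall near-equimolar second-order conversion”.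

The flasks give 15.9 % for beta, 19.0 % for gamma, 23.4 % for theta and 38.1 % for alpha, so alpha is best.

In theta at charge, left-handed substrate has a half-life of 0.16 h by the forward swap, while reagent has 6.4 h by its reaction with left-handed substrate, a ratio of 39.2. Divided by the left-handed share of 0.695, the yield of theta corresponds to 33.7 % of the substrates reacted. In gamma, reagent stands at 0.749 of its charge, so the amount spent equals 0.276 of the substrate charge. Multiplied by the share, that is 19.2 %, and the gamma outlet reads 19.0 %.

(The constants are invented; no experiment stands behind them.)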